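The numbers in the tables are calculated on assumed constants; scatter was added.

The pitfall with a dilute flask was to reckon on the whole charge of starting complex as material for ligand exchange, when the protic impurity takes its cut first.

| flask | starting complex | incoming ligand | leaving ligand | protic impurity | remark | time |
|---|---|---|---|---|---|---|
| Wednesday's | 0.97 mM | 2.5 equiv | 0.50 equiv | 0.50 mM | run made earlier |  |
| Tuesday's | 13 mM | 2.5 equiv | 0.50 equiv | 0.50 mM | run made earlier |  |
| noon | 1.2 mM | 2.50 equiv | 0.500 equiv | 0.500 mM |  | 8.0 min |
| spring | 2.5 mM | 2.50 equiv | 0.500 equiv | 0.500 mM |  | 8.0 min |
| dusk | 5.0 mM | 2.50 equiv | 0.500 equiv | 0.500 mM |  | 8.0 min |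
| autumn | 10 mM | 2.50 equiv | 0.500 equiv | 0.500 mM |  | 8.0 min |
| dawn | 20 mM | 2.50 equiv | 0.500 equiv | 0.500 mM |  | 8.0 min |

| run | time / min | complex with one exchanged / % | starting complex / % |
|---|---|---|---|
| Wednesday's | 0.333 | 0.3 | 53.4 |
| Wednesday's | 0.667 | 2.2 | 48.3 |
| Wednesday's | 1.50 | 2.5 | 44.2 |
| Wednesday's | 4.00 | 5.0 | 37.7 |
| Tuesday's | 0.500 | 22.8 | 65.1 |
| Tuesday's | 1.33 | 30.0 | 35.1 |
| Tuesday's | 2.50 | 24.9 | 15.3 |
| Tuesday's | 4.00 | 14.0 | 5.3 |

(each reading ± 0.5 percentage points)

- the numbers in the tables scatter with a standard deviation of 0.5 percentage points
- on the list of suspects stand: starting complex + incoming ligand -> leaving ligand + complex with one exchanged; complex with one exchanged + incoming ligand -> leaving ligand + complex with two exchanged; complex with two exchanged + incoming ligand -> leaving ligand + complex with three exchanged; protic impurity + starting complex -> quenched substrate; complex with one exchanged -> over-reaction product; leaving ligand + starting complex -> side product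
- "hardly changes" means that all values lie within two and a half points (for a concentration: within two and a half percent of the largest)

- amount of complex with one exchanged at the end, in percent of the starting complex charged for noon, spring, dusk, autumn, dawn, in this order
- the course of these numbers from the first flask to the last (rises, then falls / falls, then rises / hardly changes / rises all the way / falls all the way)

I read the two runs as a ladder of time scales. On the first rung, the first reading of Wednesday's run, at 0.333 min, showed a loss of 0.452 mM of starting complex, against 0.50 mM of protic impurity charged, so I took the quench as one to one. For noon that gave 58.3 % as the live share, the fraction of the charge of starting complex that the impurity, taken one to one, leaves to react.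

On the second rung, the starting complex fell on with a half-life that I read as 0.931 min between 0.500 min and 1.33 min on Tuesday's run and 10.9 min between 1.50 min and 4.00 min on Wednesday's, so over these stretches the more dilute run read slower.

On the third rung, the complex with one exchanged had its highest reading on Tuesday's run at 1.33 min, 30.0 %, and was down to 14.0 % by 4.00 min. On Wednesday's run its highest reading came last, 5.0 % at 4.00 min. I therefore expected a row with a maximum inside it.

The live share is my own reckoning and sets no row value; the last column is the forecast's.

| Flask | Charge | Live share | Forecast |
|---|---|---|---|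
| noon | 1.2 mM | 58.3 % | 6.8 % |
| spring | 2.5 mM | 80.0 % | 11.4 % |
| dusk | 5.0 mM | 90.0 % | 11 % |
| autumn | 10 mM | 95.0 % | 5.5 % |
| dawn | 20 mM | 97.5 % | 1.7 % |

The forecast called the course "rises, then falls", holding that “dilute flasks are quenched and slow, while concentrated flasks have already passed their maximum by 8 min”.

The flasks gave 5.33 %, 8.73 %, 7.83 %, 3.75 % and 0.991 %, a course that rises, then falls.

    starting complex + incoming ligand → leaving ligand + complex with one exchanged (k = 0.350 M⁻¹ s⁻¹)
    complex with one exchanged + incoming ligand → leaving ligand + complex with two exchanged (k = 0.140 M⁻¹ s⁻¹)
    complex with two exchanged + incoming ligand → leaving ligand + complex with three exchanged (k = 0.100 M⁻¹ s⁻¹)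
    protic impurity + starting complex → quenched substrate (k = 160 M⁻¹ s⁻¹)
    complex with one exchanged → over-reaction product (k = 0.00640 s⁻¹)
    leaving ligand + starting complex → side product (k = 0.280 M⁻¹ s⁻¹)

At 8.00 min, the noon flask's starting complex and everything made from it without quenching summed to 58.3 %, against its live share of 58.3 %, and the dawn flask's to 97.5 %, against 97.5 %. In the noon flask, the complex with one exchanged had a half-life of 1.8 min by over-reaction alone, shorter than the pseudo-first-order 28 min by second exchange alone at the charged incoming ligand. At the end of the noon flask, over-reaction used it 17 times as fast as second exchange, and 15.2 % of over-reaction product stood beside 0.888 % of complex with two exchanged.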